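**Plan**

- Retrosynthetic cuts: (a) the methyl ester back to a silyl-protected primary alcohol; (b) the two C–O bonds of the 1,2-dioxane (numbered O1, O2, C3 bearing the propanoate, C6 bearing the methyl) — O–C3 by intramolecular SN2, O–C6 by perhydrolysis of an epoxide, the extra C5 hydroxyl being removed by dehydration and diimide; (c) the C4–C5 bond (alkenylalanate plus chiral epoxide); (d) the exocyclic methylene (ketone plus ylide); (e) the ring bond between the C(CH3)2 carbon and its CH2 neighbour (radical ring closure); (f) the carbinol–CH(OH) bond (Barbier), back to a tetrasubstituted allylic alcohol.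
- Forward order: an acyclic chain is built around the future carbinol carbon, the cyclohexane is closed, the methylene is installed, the side chain is added in one convergent coupling, and the 1,2-dioxane is made last.
- Enabling feature: in the carbocycle the C(CH3)2 carbon lies between the tertiary carbinol carbon and a ring CH2. It is therefore the tertiary radical that an isopropenyl group on the carbinol carbon gives on H-atom addition, and the ring CH2 is the free terminus of a 1,1-disubstituted alkene whose inner carbon (later a ring CH2) carries a removable sulfonyl group, so the six-membered ring closes 6-endo.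
- Stereochemistry: the ring carbinol comes from a Sharpless asymmetric epoxidation (its C–O bond is never broken afterwards); C2 of the propanoate from (R)-Roche ester; C3 from a hydrolytic kinetic resolution followed by one inversion in the peroxide ring closure; C6 from a Shi epoxidation followed by inversion in the perhydrolysis.
- Helpers taken out later: the sulfone (step 10), the secondary hydroxyl next to the carbinol (steps 11 and 12), the alkynyl silane (step 10), the C5 hydroxyl (steps 23 and 24) and the silyl ethers (step 25).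

Key step: step 9

Abbreviations: TMS = trimethylsilyl; TES = triethylsilyl; TBS = tert-butyldimethylsilyl; Cy* = (1S)-2,2-dimethyl-6-methylidene-1-[(triethylsilyl)oxy]cyclohexyl; IBX = 2-iodoxybenzoic acid; salen = N,N′-bis(3,5-di-tert-butylsalicylidene)cyclohexane-1,2-diamine dianion; Shi ketone = 1,2:4,5-di-O-isopropylidene-β-D-erythro-hexo-2,3-diulo-2,6-pyranose (from D-fructose); Martin sulfurane = Ph2S[OC(CF3)2Ph]2.

Remark: the centers created in steps 8 and 9 and destroyed in steps 10 and 11 are carried as epimer mixtures and are written without configuration in the SMILES.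

**Route**

Step 1
Reactants: 1 but-2-yn-1-ol; 2 (4-bromobut-1-yn-1-yl)trimethylsilane
Product: 5 (2Z)-3-iodo-2-[4-(trimethylsilyl)but-3-yn-1-yl]but-2-en-1-ol, via Grignard reagent 3 (not isolated), via alkenylmagnesium chelate 4 (not isolated)
Conditions: Mg, THF (2 to 3); then 1 (0.4 equiv), CuI (10 mol %), THF, reflux; then I2, −78 to 0 °C
Reagents that add atoms: iodine, II
Why: Copper-catalysed anti-carbomagnesiation of a propargylic alcohol should put the alkyl group on the carbon next to the carbinol and magnesium on the distal carbon in a five-membered chelate, and iodinolysis of the C–Mg bond then gives the iodoalkene; its geometry is of no consequence because step 2 makes both distal substituents methyl.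

Step 2
Reactants: 5 (2Z)-3-iodo-2-[4-(trimethylsilyl)but-3-yn-1-yl]but-2-en-1-ol
Product: 6 3-methyl-2-[4-(trimethylsilyl)but-3-yn-1-yl]but-2-en-1-ol
Conditions: Me2Zn (2.5 equiv), Pd(dppf)Cl2 (5 mol %), THF, 50 °C
Reagents that add atoms: dimethylzinc, C[Zn]C
Why: Negishi cross-coupling of the alkenyl iodide should replace iodine by methyl while the hydroxyl is carried as its zinc alkoxide.

Step 3
Reactants: 6 3-methyl-2-[4-(trimethylsilyl)but-3-yn-1-yl]but-2-en-1-ol
Product: 7 {(2R)-3,3-dimethyl-2-[4-(trimethylsilyl)but-3-yn-1-yl]oxiran-2-yl}methanol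
Conditions: Ti(OiPr)4 (10 mol %), D-(−)-diisopropyl tartrate (12 mol %), t-BuOOH, 4 Å molecular sieves, CH2Cl2, −20 °C
Reagents that add atoms: tert-butyl hydroperoxide, CC(C)(C)OO
Why: Sharpless asymmetric epoxidation of the primary tetrasubstituted allylic alcohol under reagent control; the D-(−)-tartrate delivers oxygen to the face opposite to that used by the natural ester and should give the (R)-epoxide, which fixes the future ring carbinol center.

Step 4
Reactants: 7 {(2R)-3,3-dimethyl-2-[4-(trimethylsilyl)but-3-yn-1-yl]oxiran-2-yl}methanol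
Product: 8 (2S)-3-methyl-2-[4-(trimethylsilyl)but-3-yn-1-yl]but-3-ene-1,2-diol
Conditions: Ti(OiPr)4 (1.5 equiv), CH2Cl2, rt
Reagents that add atoms: none
Why: Hydroxyl-directed Ti(OiPr)4-promoted isomerisation of a 2,3-epoxy alcohol to an allylic 1,2-diol: the chelated Lewis acid should cleave the distal O–C(CH3)2 bond and a methyl proton is lost, so the carbinol C–O bond and its configuration are retained.

Step 5
Reactants: 8 (2S)-3-methyl-2-[4-(trimethylsilyl)but-3-yn-1-yl]but-3-ene-1,2-diol
Product: 9 (2S)-2-hydroxy-3-methyl-2-[4-(trimethylsilyl)but-3-yn-1-yl]but-3-enal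
Conditions: IBX, DMSO, rt; used crude
Reagents that add atoms: none
Why: IBX oxidation should take the primary hydroxyl of the 1,2-diol to the aldehyde without glycol cleavage and leave the tertiary hydroxyl untouched.

Step 6
Reactants: 10 phenyl vinyl sulfone
Product: 11 2-(phenylsulfonyl)prop-2-en-1-ol
Conditions: 37% aq. CH2O, DABCO, THF, rt
Reagents that add atoms: formaldehyde, C=O
Why: Morita–Baylis–Hillman hydroxymethylation at the α-carbon of the vinyl sulfone.

Step 7
Reactants: 11 2-(phenylsulfonyl)prop-2-en-1-ol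
Product: 12 3-bromo-2-(phenylsulfonyl)prop-1-ene
Conditions: PBr3 (0.4 equiv), Et2O, 0 °C
Reagents that add atoms: phosphorus tribromide, BrP(Br)Br
Why: Standard conversion of a primary allylic alcohol into the bromide; direct and allylic substitution give the same product here.

Step 8
Reactants: 9 (2S)-2-hydroxy-3-methyl-2-[4-(trimethylsilyl)but-3-yn-1-yl]but-3-enal; 12 3-bromo-2-(phenylsulfonyl)prop-1-ene
Product: 13 (5S)-6-methyl-2-(phenylsulfonyl)-5-[4-(trimethylsilyl)but-3-yn-1-yl]hepta-1,6-diene-4,5-diol (both C-4 epimers)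
Conditions: Zn dust, THF/sat. aq. NH4Cl, rt
Reagents that add atoms: none
Why: Zinc-mediated Barbier allylation in aqueous medium tolerates the free α-hydroxy aldehyde and attaches the three-carbon sulfonylalkene unit; the new carbinol center should form mainly under chelation control, but both epimers are used because it becomes a ketone in step 11.

Step 9
Reactants: 13 (5S)-6-methyl-2-(phenylsulfonyl)-5-[4-(trimethylsilyl)but-3-yn-1-yl]hepta-1,6-diene-4,5-diol (both C-4 epimers)
Product: 14 (1S)-6,6-dimethyl-4-(phenylsulfonyl)-1-[4-(trimethylsilyl)but-3-yn-1-yl]cyclohexane-1,2-diol (epimers at C-2 and C-4)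
Conditions: Fe(acac)3 (30 mol %), PhSiH3 (2.5 equiv), EtOH/(CH2OH)2 5:1, 0.02 M, 60 °C
Reagents that add atoms: none
Why: The iron hydride formed from Fe(acac)3 and PhSiH3 should transfer a hydrogen atom to the CH2 terminus of the isopropenyl group and so place a tertiary radical on the carbon that carries the two methyl groups; this nucleophilic radical adds to the unsubstituted CH2 terminus of the 2-sulfonylalkene, and the α-sulfonyl radical is reduced by divalent iron to the carbanion and protonated by ethanol. The closest known reaction type is the metal-hydride hydrogen-atom-transfer reductive coupling of an unactivated alkene with an electron-poor alkene (radical conjugate addition), here run intramolecularly. The cyclohexane closes in the 6-endo-trig mode, since both carbons of the acceptor alkene end up in the ring; the 5-exo alternative would require attack at the fully substituted, sulfonyl-bearing carbon against both polarity and steric demand. The only new stereocenter is the sulfonyl-bearing carbon, which forms without control and is erased in step 10, while the neighbouring quaternary carbinol center has no hydrogen and cannot epimerise. The step needs chemoselective hydrogen-atom transfer, secured because the isopropenyl group is the only electron-rich alkene (the alkyne is internal and silylated, the other alkene is electron-poor), and ring closure faster than reduction of the radical or its 5-exo addition to the alkyne, which high dilution, the polarity match with the sulfonylalkene and the branched tether should favour.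

Step 10
Reactants: 14 (1S)-6,6-dimethyl-4-(phenylsulfonyl)-1-[4-(trimethylsilyl)but-3-yn-1-yl]cyclohexane-1,2-diol (epimers at C-2 and C-4)
Product: 15 (1S)-1-(but-3-yn-1-yl)-6,6-dimethylcyclohexane-1,2-diol (both C-2 epimers)
Conditions: Na(Hg) (6% Na), MeOH/THF, −20 °C to rt
Reagents that add atoms: none
Why: Reductive desulfonylation (two-electron cleavage of the C–S bond, then protonation) removes the activating group, and the methoxide formed should also cleave the alkynyl C–Si bond.

Step 11
Reactants: 15 (1S)-1-(but-3-yn-1-yl)-6,6-dimethylcyclohexane-1,2-diol (both C-2 epimers)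
Product: 16 (2S)-2-(but-3-yn-1-yl)-2-hydroxy-3,3-dimethylcyclohexan-1-one
Conditions: IBX, DMSO, rt
Reagents that add atoms: none
Why: IBX oxidises the secondary alcohol of a 1,2-diol to the α-hydroxy ketone without C–C cleavage, which converges both carbinol epimers.

Step 12
Reactants: 16 (2S)-2-(but-3-yn-1-yl)-2-hydroxy-3,3-dimethylcyclohexan-1-one
Product: 17 (1S)-1-(but-3-yn-1-yl)-2,2-dimethyl-6-methylidenecyclohexan-1-ol
Conditions: Ph3PCH3Br (5 equiv), KOtBu (4.8 equiv), toluene, 0 to 80 °C
Reagents that add atoms: methyltriphenylphosphonium bromide, C[P+](c1ccccc1)(c1ccccc1)c1ccccc1.[Br-]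
Why: Wittig methylenation with excess ylide (hydroxyl and alkyne are deprotonated in the flask) should install the exocyclic methylene; the adjacent quaternary carbinol center cannot epimerise.

Step 13
Reactants: 17 (1S)-1-(but-3-yn-1-yl)-2,2-dimethyl-6-methylidenecyclohexan-1-ol
Product: 18 {[(1S)-1-(but-3-yn-1-yl)-2,2-dimethyl-6-methylidenecyclohexyl]oxy}triethylsilane
Conditions: TESOTf, 2,6-lutidine, CH2Cl2, −78 to 0 °C
Reagents that add atoms: triethylsilyl trifluoromethanesulfonate, CC[Si](CC)(CC)OS(=O)(=O)C(F)(F)F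
Why: Silylation of the hindered tertiary alcohol with the silyl triflate; the ether keeps this hydroxyl from attacking, in the 5-exo mode, the epoxide made in step 20.

Step 14
Reactants: 19 methyl (2R)-3-hydroxy-2-methylpropanoate
Product: 20 methyl (2R)-3-[(tert-butyldimethylsilyl)oxy]-2-methylpropanoate
Conditions: TBSCl, imidazole, DMF, rt
Reagents that add atoms: tert-butyldimethylsilyl chloride, CC(C)(C)[Si](C)(C)Cl
Why: Standard silyl protection of the primary alcohol; the stereocenter is not involved.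

Step 15
Reactants: 20 methyl (2R)-3-[(tert-butyldimethylsilyl)oxy]-2-methylpropanoate
Product: 21 (2R)-3-[(tert-butyldimethylsilyl)oxy]-2-methylpropanal
Conditions: DIBAL-H (1.05 equiv), CH2Cl2, −78 °C; potassium sodium tartrate work-up
Reagents that add atoms: none
Why: Partial reduction of the ester at −78 °C should stop at the aldehyde through the stable tetrahedral aluminium alkoxide, with the α-stereocenter retained.

Step 16
Reactants: 21 (2R)-3-[(tert-butyldimethylsilyl)oxy]-2-methylpropanal
Product: 23 tert-butyldimethyl{[(2R)-2-(oxiran-2-yl)propyl]oxy}silane (both oxirane epimers), via lithium chlorohydrin alkoxide 22 (not isolated)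
Conditions: ICH2Cl, MeLi·LiBr, THF, −78 °C to rt
Reagents that add atoms: chloroiodomethane, ClCI
Why: Chloromethyllithium adds to the aldehyde at −78 °C faster than α-epimerisation and the chlorohydrin alkoxide closes to the epoxide on warming; the new center is expected to form with low selectivity and is corrected in step 17.

Step 17
Reactants: 23 tert-butyldimethyl{[(2R)-2-(oxiran-2-yl)propyl]oxy}silane (both oxirane epimers)
Product: 24 tert-butyldimethyl{[(2R)-2-[(2S)-oxiran-2-yl]propyl]oxy}silane
Conditions: (S,S)-(salen)Co(OAc) (1 mol %, trivalent cobalt), H2O (slight excess over the (2R)-oxirane epimer), THF, 0 °C to rt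
Reagents that add atoms: none
Why: Jacobsen hydrolytic kinetic resolution under catalyst control: the (S,S)-catalyst, the enantiomer that hydrates (R)-alkyloxiranes, should convert the unwanted oxirane epimer into its diol and leave the (S)-oxirane.

Step 18
Reactants: 18 {[(1S)-1-(but-3-yn-1-yl)-2,2-dimethyl-6-methylidenecyclohexyl]oxy}triethylsilane; 24 tert-butyldimethyl{[(2R)-2-[(2S)-oxiran-2-yl]propyl]oxy}silane
Product: 27 (2R,3R,5E)-1-(TBSO)-8-Cy*-2,6-dimethyloct-5-en-3-ol, via alkenyldimethylalane 25 (not isolated), via lithium alkenylaluminate 26 (not isolated)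
Conditions: Me3Al (3 equiv), Cp2ZrCl2 (25 mol %), CH2Cl2, 0 °C to rt; then n-BuLi, hexane/THF, −78 to 0 °C; then 24, THF, 0 °C to rt
Reagents that add atoms: trimethylaluminium, C[Al](C)C
Why: Negishi zirconium-catalysed syn-carboalumination of the terminal alkyne (methyl to the internal carbon) gives the (E)-alkenylalane, and its butyl ate complex should open the epoxide at the CH2 terminus with retention of both the alkene geometry and the epoxide stereocenter.

Step 19
Reactants: 27 (2R,3R,5E)-1-(TBSO)-8-Cy*-2,6-dimethyloct-5-en-3-ol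
Product: 28 (2R,3R,5E)-1-(TBSO)-8-Cy*-2,6-dimethyloct-5-en-3-yl methanesulfonate
Conditions: MsCl, Et3N, CH2Cl2, 0 °C
Reagents that add atoms: methanesulfonyl chloride, CS(=O)(=O)Cl
Why: Mesylation of the only free hydroxyl, with retention at carbon, provides the leaving group for the peroxide ring closure.

Step 20
Reactants: 28 (2R,3R,5E)-1-(TBSO)-8-Cy*-2,6-dimethyloct-5-en-3-yl methanesulfonate
Product: 29 (2R,3R,5R,6R)-1-(TBSO)-8-Cy*-5,6-epoxy-2,6-dimethyloctan-3-yl methanesulfonate
Conditions: Shi ketone (30 mol %), Oxone (2KHSO5·KHSO4·K2SO4), K2CO3, Bu4NHSO4, MeCN/CH2(OMe)2/aq. Na2B4O7 buffer, 0 °C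
Reagents that add atoms: potassium peroxymonosulfate, [K+].[O-]S(=O)(=O)OO
Why: Shi epoxidation: the dioxirane of the D-fructose-derived ketone should epoxidise the (E)-trisubstituted alkene under reagent control to the (R,R)-epoxide, while the hindered exocyclic 1,1-disubstituted alkene is a poor substrate.

Step 21
Reactants: 29 (2R,3R,5R,6R)-1-(TBSO)-8-Cy*-5,6-epoxy-2,6-dimethyloctan-3-yl methanesulfonate
Product: 30 (2R,3R,5R,6S)-1-(TBSO)-8-Cy*-6-hydroperoxy-5-hydroxy-2,6-dimethyloctan-3-yl methanesulfonate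
Conditions: anhydrous H2O2 in Et2O, MoO2(acac)2 (10 mol %), 0 °C to rt
Reagents that add atoms: hydrogen peroxide, OO
Why: Molybdenum-catalysed perhydrolysis of a trisubstituted epoxide: H2O2 should attack the tertiary carbon with inversion, which sets the quaternary peroxide center and leaves the secondary C–O bond untouched.

Step 22
Reactants: 30 (2R,3R,5R,6S)-1-(TBSO)-8-Cy*-6-hydroperoxy-5-hydroxy-2,6-dimethyloctan-3-yl methanesulfonate
Product: 31 (3S,4R,6S)-6-[(2R)-1-(TBSO)propan-2-yl]-3-(2-Cy*-ethyl)-3-methyl-1,2-dioxan-4-ol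
Conditions: Cs2CO3, DMF, 0 °C to rt
Reagents that add atoms: none
Why: Intramolecular 6-exo-tet displacement of the secondary mesylate by the hydroperoxide anion should close the 1,2-dioxane with inversion at the mesylate carbon.

Step 23
Reactants: 31 (3S,4R,6S)-6-[(2R)-1-(TBSO)propan-2-yl]-3-(2-Cy*-ethyl)-3-methyl-1,2-dioxan-4-ol
Product: 32 (3S,6S)-6-[(2R)-1-(TBSO)propan-2-yl]-3-(2-Cy*-ethyl)-3-methyl-3,6-dihydro-1,2-dioxine
Conditions: Martin sulfurane, CH2Cl2, 0 °C to rt
Reagents that add atoms: none
Why: Dehydration of the secondary alcohol under neutral conditions; elimination can only go toward the ring CH2 because the other neighbour is quaternary, and no base is present that could trigger Kornblum–DeLaMare cleavage.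

Step 24
Reactants: 32 (3S,6S)-6-[(2R)-1-(TBSO)propan-2-yl]-3-(2-Cy*-ethyl)-3-methyl-3,6-dihydro-1,2-dioxine
Product: 33 (3R,6S)-6-[(2R)-1-(TBSO)propan-2-yl]-3-(2-Cy*-ethyl)-3-methyl-1,2-dioxane
Conditions: KO2CN=NCO2K, AcOH, CH2Cl2/MeOH, 0 °C to rt
Reagents that add atoms: none
Why: Diimide reduction saturates the cis ring alkene of the dihydrodioxine without touching the O–O bond; the exocyclic methylene next to the quaternary silyloxy carbon is expected to react more slowly.

Step 25
Reactants: 33 (3R,6S)-6-[(2R)-1-(TBSO)propan-2-yl]-3-(2-Cy*-ethyl)-3-methyl-1,2-dioxane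
Product: 34 (2R)-2-[(3S,6R)-6-{2-[(1S)-1-hydroxy-2,2-dimethyl-6-methylidenecyclohexyl]ethyl}-6-methyl-1,2-dioxan-3-yl]propan-1-ol
Conditions: HF·pyridine, pyridine/THF, 0 °C to rt
Reagents that add atoms: none
Why: Buffered fluoride should cleave both the primary and the tertiary silyl ether and spare the peroxide and the tertiary allylic alcohol.

Step 26
Reactants: 34 (2R)-2-[(3S,6R)-6-{2-[(1S)-1-hydroxy-2,2-dimethyl-6-methylidenecyclohexyl]ethyl}-6-methyl-1,2-dioxan-3-yl]propan-1-ol
Product: 35 (2S)-2-[(3S,6R)-6-{2-[(1S)-1-hydroxy-2,2-dimethyl-6-methylidenecyclohexyl]ethyl}-6-methyl-1,2-dioxan-3-yl]propanoic acid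
Conditions: TEMPO (20 mol %), PhI(OAc)2, MeCN/H2O, rt
Reagents that add atoms: water, O
Why: Oxoammonium-mediated oxidation takes the primary alcohol through the aldehyde hydrate to the acid and should leave the tertiary alcohol, the alkene and the peroxide untouched.

Step 27
Reactants: 35 (2S)-2-[(3S,6R)-6-{2-[(1S)-1-hydroxy-2,2-dimethyl-6-methylidenecyclohexyl]ethyl}-6-methyl-1,2-dioxan-3-yl]propanoic acid
Product: 36 methyl (2S)-2-[(3S,6R)-6-{2-[(1S)-1-hydroxy-2,2-dimethyl-6-methylidenecyclohexyl]ethyl}-6-methyl-1,2-dioxan-3-yl]propanoate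
Conditions: TMSCHN2, MeOH/toluene, 0 °C
Reagents that add atoms: (trimethylsilyl)diazomethane, C[Si](C)(C)C=[N+]=[N-]
Why: Methylation of the acid with the diazoalkane under neutral conditions avoids base that could open the β-peroxy ester.

**Compound list**

1 | but-2-yn-1-ol | CC#CCO | starting material
2 | (4-bromobut-1-yn-1-yl)trimethylsilane | C[Si](C)(C)C#CCCBr | starting material
3 | [4-(trimethylsilyl)but-3-yn-1-yl]magnesium bromide | C[Si](C)(C)C#CCC[Mg]Br | intermediate (not isolated)
4 | 3-methyl-4-[4-(trimethylsilyl)but-3-yn-1-yl]-2,5-dihydro-1,2-oxamagnesole (cyclic alkenylmagnesium alkoxide) | CC1=C(CCC#C[Si](C)(C)C)CO[Mg]1 | intermediate (not isolated)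
5 | (2Z)-3-iodo-2-[4-(trimethylsilyl)but-3-yn-1-yl]but-2-en-1-ol | C/C(I)=C(/CO)CCC#C[Si](C)(C)C | intermediate
6 | 3-methyl-2-[4-(trimethylsilyl)but-3-yn-1-yl]but-2-en-1-ol | CC(C)=C(CO)CCC#C[Si](C)(C)C | intermediate
7 | {(2R)-3,3-dimethyl-2-[4-(trimethylsilyl)but-3-yn-1-yl]oxiran-2-yl}methanol | OC[C@@]1(CCC#C[Si](C)(C)C)OC1(C)C | intermediate
8 | (2S)-3-methyl-2-[4-(trimethylsilyl)but-3-yn-1-yl]but-3-ene-1,2-diol | C=C(C)[C@@](CO)(O)CCC#C[Si](C)(C)C | intermediate
9 | (2S)-2-hydroxy-3-methyl-2-[4-(trimethylsilyl)but-3-yn-1-yl]but-3-enal | C=C(C)[C@@](C=O)(O)CCC#C[Si](C)(C)C | intermediate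
10 | phenyl vinyl sulfone | C=CS(=O)(=O)c1ccccc1 | starting material
11 | 2-(phenylsulfonyl)prop-2-en-1-ol | C=C(CO)S(=O)(=O)c1ccccc1 | intermediate
12 | 3-bromo-2-(phenylsulfonyl)prop-1-ene | C=C(CBr)S(=O)(=O)c1ccccc1 | intermediate
13 | (5S)-6-methyl-2-(phenylsulfonyl)-5-[4-(trimethylsilyl)but-3-yn-1-yl]hepta-1,6-diene-4,5-diol (both C-4 epimers) | C=C(C)[C@@](C(O)CC(=C)S(=O)(=O)c1ccccc1)(O)CCC#C[Si](C)(C)C | intermediate
14 | (1S)-6,6-dimethyl-4-(phenylsulfonyl)-1-[4-(trimethylsilyl)but-3-yn-1-yl]cyclohexane-1,2-diol (epimers at C-2 and C-4) | OC1CC(S(=O)(=O)c2ccccc2)CC(C)(C)[C@@]1(O)CCC#C[Si](C)(C)C | intermediate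
15 | (1S)-1-(but-3-yn-1-yl)-6,6-dimethylcyclohexane-1,2-diol (both C-2 epimers) | OC1CCCC(C)(C)[C@@]1(O)CCC#C | intermediate
16 | (2S)-2-(but-3-yn-1-yl)-2-hydroxy-3,3-dimethylcyclohexan-1-one | O=C1CCCC(C)(C)[C@@]1(O)CCC#C | intermediate
17 | (1S)-1-(but-3-yn-1-yl)-2,2-dimethyl-6-methylidenecyclohexan-1-ol | C=C1CCCC(C)(C)[C@@]1(O)CCC#C | intermediate
18 | {[(1S)-1-(but-3-yn-1-yl)-2,2-dimethyl-6-methylidenecyclohexyl]oxy}triethylsilane | C=C1CCCC(C)(C)[C@@]1(O[Si](CC)(CC)CC)CCC#C | intermediate
19 | methyl (2R)-3-hydroxy-2-methylpropanoate | COC(=O)[C@H](C)CO | starting material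
20 | methyl (2R)-3-[(tert-butyldimethylsilyl)oxy]-2-methylpropanoate | COC(=O)[C@H](C)CO[Si](C)(C)C(C)(C)C | intermediate
21 | (2R)-3-[(tert-butyldimethylsilyl)oxy]-2-methylpropanal | O=C[C@H](C)CO[Si](C)(C)C(C)(C)C | intermediate
22 | lithium (3R)-4-[(tert-butyldimethylsilyl)oxy]-1-chloro-3-methylbutan-2-olate (both C-2 epimers) | [Li+].[O-]C(CCl)[C@H](C)CO[Si](C)(C)C(C)(C)C | intermediate (not isolated)
23 | tert-butyldimethyl{[(2R)-2-(oxiran-2-yl)propyl]oxy}silane (both oxirane epimers) | C1OC1[C@H](C)CO[Si](C)(C)C(C)(C)C | intermediate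
24 | tert-butyldimethyl{[(2R)-2-[(2S)-oxiran-2-yl]propyl]oxy}silane | C1O[C@H]1[C@H](C)CO[Si](C)(C)C(C)(C)C | intermediate
25 | [(1E)-4-{(1S)-2,2-dimethyl-6-methylidene-1-[(triethylsilyl)oxy]cyclohexyl}-2-methylbut-1-en-1-yl]dimethylalane | C=C1CCCC(C)(C)[C@@]1(O[Si](CC)(CC)CC)CC/C(C)=C/[Al](C)C | intermediate (not isolated)
26 | lithium butyl[(1E)-4-{(1S)-2,2-dimethyl-6-methylidene-1-[(triethylsilyl)oxy]cyclohexyl}-2-methylbut-1-en-1-yl]dimethylaluminate | C=C1CCCC(C)(C)[C@@]1(O[Si](CC)(CC)CC)CC/C(C)=C/[Al-](C)(C)CCCC.[Li+] | intermediate (not isolated)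
27 | (2R,3R,5E)-1-[(tert-butyldimethylsilyl)oxy]-8-{(1S)-2,2-dimethyl-6-methylidene-1-[(triethylsilyl)oxy]cyclohexyl}-2,6-dimethyloct-5-en-3-ol | C=C1CCCC(C)(C)[C@@]1(O[Si](CC)(CC)CC)CC/C(C)=C/C[C@@H](O)[C@H](C)CO[Si](C)(C)C(C)(C)C | intermediate
28 | (2R,3R,5E)-1-[(tert-butyldimethylsilyl)oxy]-8-{(1S)-2,2-dimethyl-6-methylidene-1-[(triethylsilyl)oxy]cyclohexyl}-2,6-dimethyloct-5-en-3-yl methanesulfonate | C=C1CCCC(C)(C)[C@@]1(O[Si](CC)(CC)CC)CC/C(C)=C/C[C@H]([C@H](C)CO[Si](C)(C)C(C)(C)C)OS(C)(=O)=O | intermediate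
29 | (2R,3R,5R,6R)-1-[(tert-butyldimethylsilyl)oxy]-8-{(1S)-2,2-dimethyl-6-methylidene-1-[(triethylsilyl)oxy]cyclohexyl}-5,6-epoxy-2,6-dimethyloctan-3-yl methanesulfonate | C=C1CCCC(C)(C)[C@@]1(O[Si](CC)(CC)CC)CC[C@@]1(C)O[C@@H]1C[C@H]([C@H](C)CO[Si](C)(C)C(C)(C)C)OS(C)(=O)=O | intermediate
30 | (2R,3R,5R,6S)-1-[(tert-butyldimethylsilyl)oxy]-8-{(1S)-2,2-dimethyl-6-methylidene-1-[(triethylsilyl)oxy]cyclohexyl}-6-hydroperoxy-5-hydroxy-2,6-dimethyloctan-3-yl methanesulfonate | C=C1CCCC(C)(C)[C@@]1(O[Si](CC)(CC)CC)CC[C@](C)(OO)[C@H](O)C[C@H]([C@H](C)CO[Si](C)(C)C(C)(C)C)OS(C)(=O)=O | intermediate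
31 | (3S,4R,6S)-6-{(2R)-1-[(tert-butyldimethylsilyl)oxy]propan-2-yl}-3-(2-{(1S)-2,2-dimethyl-6-methylidene-1-[(triethylsilyl)oxy]cyclohexyl}ethyl)-3-methyl-1,2-dioxan-4-ol | C=C1CCCC(C)(C)[C@@]1(O[Si](CC)(CC)CC)CC[C@@]1(C)[C@H](O)C[C@@H]([C@H](C)CO[Si](C)(C)C(C)(C)C)OO1 | intermediate
32 | (3S,6S)-6-{(2R)-1-[(tert-butyldimethylsilyl)oxy]propan-2-yl}-3-(2-{(1S)-2,2-dimethyl-6-methylidene-1-[(triethylsilyl)oxy]cyclohexyl}ethyl)-3-methyl-3,6-dihydro-1,2-dioxine | C=C1CCCC(C)(C)[C@@]1(O[Si](CC)(CC)CC)CC[C@@]1(C)C=C[C@@H]([C@H](C)CO[Si](C)(C)C(C)(C)C)OO1 | intermediate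
33 | (3R,6S)-6-{(2R)-1-[(tert-butyldimethylsilyl)oxy]propan-2-yl}-3-(2-{(1S)-2,2-dimethyl-6-methylidene-1-[(triethylsilyl)oxy]cyclohexyl}ethyl)-3-methyl-1,2-dioxane | C=C1CCCC(C)(C)[C@@]1(O[Si](CC)(CC)CC)CC[C@@]1(C)CC[C@@H]([C@H](C)CO[Si](C)(C)C(C)(C)C)OO1 | intermediate
34 | (2R)-2-[(3S,6R)-6-{2-[(1S)-1-hydroxy-2,2-dimethyl-6-methylidenecyclohexyl]ethyl}-6-methyl-1,2-dioxan-3-yl]propan-1-ol | C=C1CCCC(C)(C)[C@@]1(O)CC[C@@]1(C)CC[C@@H]([C@H](C)CO)OO1 | intermediate
35 | (2S)-2-[(3S,6R)-6-{2-[(1S)-1-hydroxy-2,2-dimethyl-6-methylidenecyclohexyl]ethyl}-6-methyl-1,2-dioxan-3-yl]propanoic acid | C=C1CCCC(C)(C)[C@@]1(O)CC[C@@]1(C)CC[C@@H]([C@H](C)C(=O)O)OO1 | intermediate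
36 | methyl (2S)-2-[(3S,6R)-6-{2-[(1S)-1-hydroxy-2,2-dimethyl-6-methylidenecyclohexyl]ethyl}-6-methyl-1,2-dioxan-3-yl]propanoate | C=C1CCCC(C)(C)[C@@]1(O)CC[C@@]1(C)CC[C@@H]([C@H](C)C(=O)OC)OO1 | target

**Step count and weak points**

Total step count: 27. Longest linear sequence: 21 steps (steps 1–5, 8–13 and 18–27).

Step 9. The tertiary radical may be reduced to the isopropyl group, or may add 5-exo to the silylalkyne, before it reaches the sulfonylalkene. The fallback makes the same radical without a hydride source, by reductive opening of an epoxide with trivalent titanium (Nugent–RajanBabu reaction). It sets out from 7. IBX oxidation (DMSO, rt) should give (2S)-3,3-dimethyl-2-[4-(trimethylsilyl)but-3-yn-1-yl]oxirane-2-carbaldehyde F1. Zinc-mediated Barbier addition of 12 (THF/aq. NH4Cl) should then give 1-{(2R)-3,3-dimethyl-2-[4-(trimethylsilyl)but-3-yn-1-yl]oxiran-2-yl}-3-(phenylsulfonyl)but-3-en-1-ol F2 as both carbinol epimers. Cp2TiCl (from Cp2TiCl2 and Zn, THF, rt) is expected to cleave the O–C(CH3)2 bond, which leaves the radical away from the hydroxyl-bearing carbon; 6-endo addition to the sulfonylalkene, reduction and protonation on work-up lead to 14, where the route is rejoined.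

Step 21. The tertiary carbon may ionise and lose stereochemical fidelity, or the acidic medium may strip the tertiary silyl ether and allow tetrahydrofuran formation. The fallback reverses the order in which the two C–O bonds are made and sets out from 29. Displacement of the mesylate by hydroperoxide anion (50% H2O2, KOH, MeOH/THF, 0 °C; SN2 with inversion) should give (2R,3S,5R,6R)-1-(TBSO)-8-Cy*-5,6-epoxy-3-hydroperoxy-2,6-dimethyloctane F3. Mild acid (pyridinium p-toluenesulfonate or Yb(OTf)3, CH2Cl2) should then induce intramolecular 6-endo opening of the epoxide at its tertiary carbon, where the tether enforces backside attack. This gives 31 directly, so steps 21 and 22 are both replaced.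

Step 24. Diimide may also reduce the exocyclic methylene, and the dihydrodioxine from step 23 is prone to base-type Kornblum–DeLaMare cleavage on handling. The fallback removes the hydroxyl without an alkene intermediate and sets out from 31. 1,1′-Thiocarbonyldiimidazole (DMAP, CH2Cl2) should give the O-(imidazol-1-ylthiocarbonyl) derivative of 31, F4. Barton–McCombie deoxygenation (Bu3SnH at 1 M or above, Et3B/air, rt) is run at high stannane concentration so that hydrogen transfer outruns closure of the β-peroxy radical to an epoxide. It should give 33 directly, so steps 23 and 24 are both replaced.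

Further compounds
F1 | step 9 | (2S)-3,3-dimethyl-2-[4-(trimethylsilyl)but-3-yn-1-yl]oxirane-2-carbaldehyde | O=C[C@@]1(CCC#C[Si](C)(C)C)OC1(C)C
F2 | step 9 | 1-{(2R)-3,3-dimethyl-2-[4-(trimethylsilyl)but-3-yn-1-yl]oxiran-2-yl}-3-(phenylsulfonyl)but-3-en-1-ol (both carbinol epimers) | OC(CC(=C)S(=O)(=O)c1ccccc1)[C@@]1(CCC#C[Si](C)(C)C)OC1(C)C
F3 | step 21 | (2R,3S,5R,6R)-1-[(tert-butyldimethylsilyl)oxy]-8-{(1S)-2,2-dimethyl-6-methylidene-1-[(triethylsilyl)oxy]cyclohexyl}-5,6-epoxy-3-hydroperoxy-2,6-dimethyloctane | C=C1CCCC(C)(C)[C@@]1(O[Si](CC)(CC)CC)CC[C@@]1(C)O[C@@H]1C[C@@H]([C@H](C)CO[Si](C)(C)C(C)(C)C)OO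
F4 | step 24 | O-[(3S,4R,6S)-6-{(2R)-1-[(tert-butyldimethylsilyl)oxy]propan-2-yl}-3-(2-{(1S)-2,2-dimethyl-6-methylidene-1-[(triethylsilyl)oxy]cyclohexyl}ethyl)-3-methyl-1,2-dioxan-4-yl] 1H-imidazole-1-carbothioate | C=C1CCCC(C)(C)[C@@]1(O[Si](CC)(CC)CC)CC[C@@]1(C)[C@H](OC(=S)n2ccnc2)C[C@@H]([C@H](C)CO[Si](C)(C)C(C)(C)C)OO1
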